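Atom labels: C1/C5 ring fusion, C2–C3=C4(CH3) completing the five-membered ring, C6 (OH), C7 (side chain C11–C15), C9 (OAc), C10 (=CH2). The route rests on cutting C3=C4, the only double bond of the cyclopentene: ring-closing metathesis joins a C1 allyl and a C5 isopropenyl arm held trans on the finished seven-membered ring, every other olefin pairing leading only to four- or eight-to-ten-membered rings, and in the same flask cross-metathesis with 2-methyl-2-butene completes the prenyl terminus. The tetraene precursor comes from cycloheptene through an asymmetric allylic alkylation (C7), a cis-fused lactone relaying C7 to C6 and C11, and a silyloxy-directed conjugate addition/allylation (C5, C1).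

Key step: step 16

Assumption: the (S,S)-Trost ligand is taken to give the (R)-malonate 4 and (−)-Ipc2B(allyl) to add to the Si face of aldehyde 19; if either sense of induction is the reverse, the mirror-image ligand or reagent is used.

Step 1
Reactants: 1 cycloheptene
Product: 2 (±)-cyclohept-2-en-1-yl benzoate
Conditions: PhCO3t-Bu, CuBr (5 mol%), MeCN, 80 °C (1 in excess)
Reagents that add atoms: tert-butyl perbenzoate CC(C)(C)OOC(=O)c1ccccc1
Why: Kharasch–Sosnovsky allylic acyloxylation: the copper-bound benzoate traps the symmetric cycloheptenyl radical, so a single racemic allylic benzoate should form, and its stereocentre is erased in step 2.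

Step 2
Reactants: 2 (±)-cyclohept-2-en-1-yl benzoate; 3 dimethyl malonate
Product: 4 dimethyl 2-[(1R)-cyclohept-2-en-1-yl]malonate
Conditions: [Pd(η3-C3H5)Cl]2 (2.5 mol%), (S,S)-DACH-phenyl Trost ligand (7.5 mol%), Cs2CO3, CH2Cl2, rt
Reagents that add atoms: none
Why: Asymmetric allylic alkylation (Tsuji–Trost type, dynamic kinetic asymmetric transformation): both enantiomers of 2 ionise to the same meso π-allylpalladium complex and the chiral diphosphine steers the malonate to one enantiotopic terminus, which sets C7 stereoconvergently.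

Step 3
Reactants: 4 dimethyl 2-[(1R)-cyclohept-2-en-1-yl]malonate
Product: 6 2-[(1S)-cyclohept-2-en-1-yl]acetic acid, via malonic diacid 5 (not isolated)
Conditions: NaOH, MeOH/H2O, 70 °C; aq. HCl; then neat, 150 °C
Reagents that add atoms: sodium hydroxide [Na+].[OH-]
Why: Ester saponification followed by thermal decarboxylation of the malonic acid through the usual six-membered transition state; the allylic stereocentre C7 is not acidic and should survive.

Step 4
Reactants: 6 2-[(1S)-cyclohept-2-en-1-yl]acetic acid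
Product: 7 (3aS,8R,8aR)-8-iodooctahydro-2H-cyclohepta[b]furan-2-one
Conditions: I2, NaHCO3, MeCN/H2O, 0 °C, dark
Reagents that add atoms: iodine II
Why: Iodolactonisation under kinetic conditions: 5-exo opening of the iodonium ion by the carboxylate in an anti addition can only give the cis-fused γ-lactone, so C7 dictates the C6–O configuration (cis to the acetic arm) and places iodine trans at C5.

Step 5
Reactants: 7 iodolactone
Product: 8 (3aS,8aR)-3,3a,4,5,6,8a-hexahydro-2H-cyclohepta[b]furan-2-one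
Conditions: DBU, toluene, 90 °C
Reagents that add atoms: none
Why: E2 dehydroiodination: only a C1–H can be antiperiplanar to the C5–I bond (H6 is cis to iodine), so the double bond should form at C5=C1 and the allylic lactone is kept.

Step 6
Reactants: 8 unsaturated cis-lactone
Product: 10 (3S,3aS,8aS)-3-methyl-3,3a,4,5,6,8a-hexahydro-2H-cyclohepta[b]furan-2-one, via lithium enolate 9 (not isolated)
Conditions: LDA, THF, −78 °C; MeI, −78 → −40 °C
Reagents that add atoms: iodomethane CI
Why: Lactone enolate alkylation: iodomethane approaches the enolate on the convex face of the cis-fused bicycle, anti to the C7–C8 bond, which sets C11 with the methyl group cis to H7.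

Step 7
Reactants: 10 methyl lactone
Product: 11 (2S)-2-[(1S,2S)-2-hydroxycyclohept-3-en-1-yl]-N-methoxy-N-methylpropanamide
Conditions: MeNH(OMe)·HCl, AlMe3, CH2Cl2, 0 °C → rt
Reagents that add atoms: N,O-dimethylhydroxylamine hydrochloride CNOC.Cl
Why: Weinreb aminolysis of the γ-lactone by the aluminium amide, which should free the C6 allylic alcohol and turn C12 into an amide that tolerates the later enone, cuprate and enolate chemistry without touching C11.

Step 8
Reactants: 11 hydroxy Weinreb amide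
Product: 12 (2S)-2-[(1S,2S)-2-(tert-butyldimethylsilyloxy)cyclohept-3-en-1-yl]-N-methoxy-N-methylpropanamide
Conditions: TBSOTf, 2,6-lutidine, CH2Cl2, −78 → 0 °C
Reagents that add atoms: tert-butyldimethylsilyl triflate CC(C)(C)[Si](C)(C)OS(=O)(=O)C(F)(F)F
Why: Silylation of the secondary alcohol with the silyl triflate; it blocks relactonisation and installs the bulky γ-substituent that will direct step 10.

Step 9
Reactants: 12 silyl ether
Product: 13 (2S)-2-[(1S,2S)-2-(tert-butyldimethylsilyloxy)-5-oxocyclohept-3-en-1-yl]-N-methoxy-N-methylpropanamide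
Conditions: CrO3, 3,5-dimethylpyrazole, CH2Cl2, −20 °C
Reagents that add atoms: chromium trioxide O=[Cr](=O)=O
Why: Allylic oxidation with the CrO3·3,5-dimethylpyrazole complex at the only allylic methylene (C10), as known for cycloalkenyl silyl ethers, should give the γ-silyloxy enone without moving the double bond.

Step 10
Reactants: 13 γ-silyloxy enone
Product: 15 (2S)-2-[(1S,2R,3S,4R)-2-(tert-butyldimethylsilyloxy)-5-oxo-4-(prop-2-en-1-yl)-3-(prop-1-en-2-yl)cycloheptyl]-N-methoxy-N-methylpropanamide, via bromomagnesium enolate 14 (not isolated)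
Conditions: isopropenylMgBr, CuBr·SMe2 (20 mol%), THF, −78 → −40 °C; then allyl iodide, HMPA, −40 → 0 °C
Reagents that add atoms: isopropenylmagnesium bromide C=C(C)[Mg]Br; allyl iodide C=CCI
Why: Copper-catalysed conjugate addition followed by enolate alkylation (vicinal three-component coupling): the isopropenyl group adds to C5 anti to the γ-silyloxy group and the cis C7 side chain, and the regiodefined enolate is allylated at C1 trans to the new C5 substituent.

Step 11
Reactants: 15 trans-2-allyl-3-isopropenyl cycloheptanone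
Product: 17 (2S)-2-[(1S,2R,3S,4R,6R)-2-(tert-butyldimethylsilyloxy)-6-hydroxy-5-oxo-4-(prop-2-en-1-yl)-3-(prop-1-en-2-yl)cycloheptyl]-N-methoxy-N-methylpropanamide, via potassium enolate 16 (not isolated)
Conditions: KHMDS, THF, −78 °C; 2-(phenylsulfonyl)-3-phenyloxaziridine, −78 °C; NH4Cl
Reagents that add atoms: 2-(phenylsulfonyl)-3-phenyloxaziridine O=S(=O)(N1OC1c1ccccc1)c1ccccc1
Why: Kinetic deprotonation at the less substituted α-carbon C9 and enolate hydroxylation with the sulfonyloxaziridine (Davis oxidation), the reagent approaching anti to the pseudoaxial C1 allyl group and the C7 side chain, which should place the C9 hydroxyl cis to H1.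

Step 12
Reactants: 17 α-hydroxy ketone
Product: 18 (2S)-2-[(1S,2R,3S,4R,6R)-2-(tert-butyldimethylsilyloxy)-6-hydroxy-5-methylidene-4-(prop-2-en-1-yl)-3-(prop-1-en-2-yl)cycloheptyl]-N-methoxy-N-methylpropanamide
Conditions: Zn, CH2Br2, TiCl4, THF/CH2Cl2, 0 °C → rt
Reagents that add atoms: dibromomethane BrCBr
Why: Takai–Lombardo methylenation: the non-basic gem-dimetallic titanium reagent olefinates hindered, enolisable ketones without epimerising C1 or C9 and should leave the Weinreb amide untouched.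

Step 13
Reactants: 18 methylidene Weinreb amide
Product: 19 (2S)-2-[(1S,2R,3S,4R,6R)-2-(tert-butyldimethylsilyloxy)-6-hydroxy-5-methylidene-4-(prop-2-en-1-yl)-3-(prop-1-en-2-yl)cycloheptyl]propanal
Conditions: DIBAL-H (3 equiv), THF, −78 °C; Rochelle salt
Reagents that add atoms: none
Why: Hydride reduction of the Weinreb amide stops at the chelated tetrahedral aluminate, which releases the aldehyde only on work-up, so over-reduction and C11 epimerisation should be avoided (the extra hydride covers the free C9 hydroxyl).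

Step 14
Reactants: 19 α-methyl aldehyde
Product: 20 (1R,3S,4R,5S,6R)-4-(tert-butyldimethylsilyloxy)-3-[(2S,3S)-3-hydroxyhex-5-en-2-yl]-7-methylidene-6-(prop-2-en-1-yl)-5-(prop-1-en-2-yl)cycloheptan-1-ol
Conditions: (−)-Ipc2B(allyl) (2.5 equiv), Et2O, −78 °C; then NaOH, H2O2
Reagents that add atoms: (−)-B-allyldiisopinocampheylborane C=CCB([C@@H]1C[C@@H]2C[C@@H](C2(C)C)[C@H]1C)[C@@H]1C[C@@H]2C[C@@H](C2(C)C)[C@H]1C
Why: Brown asymmetric allylboration through a closed chair transition state: the (−)-Ipc reagent delivers the allyl group to the Si face, which is also the Felkin face of the α-methyl aldehyde (matched case), setting C12 as S with the 11,12-syn relationship.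

Step 15
Reactants: 20 diol
Product: 21 (1R,3S,4R,5S,6R)-3-[(2S,3S)-3-acetoxyhex-5-en-2-yl]-4-(tert-butyldimethylsilyloxy)-7-methylidene-6-(prop-2-en-1-yl)-5-(prop-1-en-2-yl)cycloheptyl acetate
Conditions: Ac2O, DMAP, pyridine, CH2Cl2, rt
Reagents that add atoms: acetic anhydride CC(=O)OC(C)=O
Why: DMAP-catalysed acylation (Steglich-type) of both free secondary alcohols at C9 and C12, while the C6 oxygen stays silylated.

Step 16
Reactants: 21 tetraene diacetate
Product: 23 (3aS,4R,5S,7R,8aR)-5-[(2S,3S)-3-acetoxy-6-methylhept-5-en-2-yl]-4-(tert-butyldimethylsilyloxy)-3-methyl-8-methylidene-1,3a,4,5,6,7,8,8a-octahydroazulen-7-yl acetate, via allyl-side-chain hydroazulene 22 (not isolated)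
Conditions: Grubbs II (5 mol%), CH2Cl2 (2 mM), 40 °C; then 2-methyl-2-butene (excess), 40 °C, sealed
Reagents that add atoms: 2-methyl-2-butene CC=C(C)C
Why: Ruthenium-alkylidene olefin metathesis (Chauvin [2+2]/cycloreversion): the catalyst loads on the monosubstituted C1 allyl group, the alkylidene adds across the C5 isopropenyl olefin and cycloreversion releases ethylene and the C3=C4 bond; the 2-methyl-2-butene added afterwards cross-metathesises the remaining terminal side-chain olefin to the prenyl group with loss of propene. The closest known reaction types are ring-closing metathesis of allyl/isopropenyl pairs on cycloalkanes to trisubstituted trans-fused cyclopentenes and prenyl-forming cross-metathesis with 2-methyl-2-butene. The five-membered carbocycle C1–C2–C3=C4–C5 is closed by ring-closing metathesis between two exocyclic arms; no new stereocentre is created, and the trans ring fusion follows from the C1/C5 configurations, which cannot epimerise once C10 is a methylidene. The step needs chemoselectivity among four olefins: the hindered 1,1-disubstituted C10 methylidene could only give cyclobutenes and the side-chain allyl group only eight- to ten-membered rings, so five-ring closure should win at high dilution, and the side-chain terminus (or its homodimer) is funnelled to the prenyl group by the excess trisubstituted olefin.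

Step 17
Reactants: 23 silyl ether of the target
Product: 24 (3aS,4R,5S,7R,8aR)-5-[(2S,3S)-3-acetoxy-6-methylhept-5-en-2-yl]-4-hydroxy-3-methyl-8-methylidene-1,3a,4,5,6,7,8,8a-octahydroazulen-7-yl acetate (CNP0151479.2)
Conditions: HF·pyridine, THF/pyridine, 0 °C → rt
Reagents that add atoms: none
Why: Fluoride-mediated desilylation under buffered acidic conditions, which should free the hindered C6 alcohol without acetate cleavage, acyl migration or ionisation of the allylic acetate.

Compound list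
1 | cycloheptene | C1=CCCCCC1 | starting material
2 | (±)-cyclohept-2-en-1-yl benzoate | O=C(OC1C=CCCCC1)c1ccccc1 | intermediate
3 | dimethyl malonate | COC(=O)CC(=O)OC | starting material
4 | dimethyl 2-[(1R)-cyclohept-2-en-1-yl]malonate | C1CC[C@@H](C(C(=O)OC)C(=O)OC)C=CC1 | intermediate
5 | 2-[(1R)-cyclohept-2-en-1-yl]malonic acid (not isolated) | C1CC[C@@H](C(C(=O)O)C(=O)O)C=CC1 | intermediate
6 | 2-[(1S)-cyclohept-2-en-1-yl]acetic acid | C1CC[C@@H](CC(=O)O)C=CC1 | intermediate
7 | (3aS,8R,8aR)-8-iodooctahydro-2H-cyclohepta[b]furan-2-one (cis-fused lactone, iodine trans to the ring oxygen) | C1CC[C@H]2CC(=O)O[C@H]2[C@H](I)C1 | intermediate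
8 | (3aS,8aR)-3,3a,4,5,6,8a-hexahydro-2H-cyclohepta[b]furan-2-one | C1CC[C@H]2CC(=O)O[C@H]2C=C1 | intermediate
9 | lithium enolate of 8 (lithium 3a,4,5,6-tetrahydro-8aH-cyclohepta[b]furan-2-olate, ring fusion as in 8; not isolated) | C1CC[C@H]2C=C(O[Li])O[C@H]2C=C1 | intermediate
10 | (3S,3aS,8aS)-3-methyl-3,3a,4,5,6,8a-hexahydro-2H-cyclohepta[b]furan-2-one (methyl on the convex face, cis to H3a) | C1CC[C@H]2[C@H](C)C(=O)O[C@H]2C=C1 | intermediate
11 | (2S)-2-[(1S,2S)-2-hydroxycyclohept-3-en-1-yl]-N-methoxy-N-methylpropanamide | C1CC[C@@H]([C@H](C)C(=O)N(C)OC)[C@@H](O)C=C1 | intermediate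
12 | (2S)-2-[(1S,2S)-2-(tert-butyldimethylsilyloxy)cyclohept-3-en-1-yl]-N-methoxy-N-methylpropanamide | C1CC[C@@H]([C@H](C)C(=O)N(C)OC)[C@@H](O[Si](C)(C)C(C)(C)C)C=C1 | intermediate
13 | (2S)-2-[(1S,2S)-2-(tert-butyldimethylsilyloxy)-5-oxocyclohept-3-en-1-yl]-N-methoxy-N-methylpropanamide | O=C1CC[C@@H]([C@H](C)C(=O)N(C)OC)[C@@H](O[Si](C)(C)C(C)(C)C)C=C1 | intermediate
14 | bromomagnesium enolate of the conjugate adduct (O–MgBr on C10, C10=C1; C5, C6, C7 and C11 as in 15; not isolated) | Br[Mg]OC=1CC[C@@H]([C@H](C)C(=O)N(C)OC)[C@@H](O[Si](C)(C)C(C)(C)C)[C@H](C(C)=C)C=1 | intermediate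
15 | (2S)-2-[(1S,2R,3S,4R)-2-(tert-butyldimethylsilyloxy)-5-oxo-4-(prop-2-en-1-yl)-3-(prop-1-en-2-yl)cycloheptyl]-N-methoxy-N-methylpropanamide | O=C1CC[C@@H]([C@H](C)C(=O)N(C)OC)[C@@H](O[Si](C)(C)C(C)(C)C)[C@H](C(C)=C)[C@H]1CC=C | intermediate
16 | potassium enolate of 15 (O–K on C10, C9=C10; other centres as in 15; not isolated) | [K]OC1=CC[C@@H]([C@H](C)C(=O)N(C)OC)[C@@H](O[Si](C)(C)C(C)(C)C)[C@H](C(C)=C)[C@H]1CC=C | intermediate
17 | (2S)-2-[(1S,2R,3S,4R,6R)-2-(tert-butyldimethylsilyloxy)-6-hydroxy-5-oxo-4-(prop-2-en-1-yl)-3-(prop-1-en-2-yl)cycloheptyl]-N-methoxy-N-methylpropanamide | O=C1[C@H](O)C[C@@H]([C@H](C)C(=O)N(C)OC)[C@@H](O[Si](C)(C)C(C)(C)C)[C@H](C(C)=C)[C@H]1CC=C | intermediate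
18 | (2S)-2-[(1S,2R,3S,4R,6R)-2-(tert-butyldimethylsilyloxy)-6-hydroxy-5-methylidene-4-(prop-2-en-1-yl)-3-(prop-1-en-2-yl)cycloheptyl]-N-methoxy-N-methylpropanamide | C=C1[C@H](O)C[C@@H]([C@H](C)C(=O)N(C)OC)[C@@H](O[Si](C)(C)C(C)(C)C)[C@H](C(C)=C)[C@H]1CC=C | intermediate
19 | (2S)-2-[(1S,2R,3S,4R,6R)-2-(tert-butyldimethylsilyloxy)-6-hydroxy-5-methylidene-4-(prop-2-en-1-yl)-3-(prop-1-en-2-yl)cycloheptyl]propanal | C=C1[C@H](O)C[C@@H]([C@H](C)C=O)[C@@H](O[Si](C)(C)C(C)(C)C)[C@H](C(C)=C)[C@H]1CC=C | intermediate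
20 | (1R,3S,4R,5S,6R)-4-(tert-butyldimethylsilyloxy)-3-[(2S,3S)-3-hydroxyhex-5-en-2-yl]-7-methylidene-6-(prop-2-en-1-yl)-5-(prop-1-en-2-yl)cycloheptan-1-ol | C=C1[C@H](O)C[C@@H]([C@H](C)[C@H](CC=C)O)[C@@H](O[Si](C)(C)C(C)(C)C)[C@H](C(C)=C)[C@H]1CC=C | intermediate
21 | (1R,3S,4R,5S,6R)-3-[(2S,3S)-3-acetoxyhex-5-en-2-yl]-4-(tert-butyldimethylsilyloxy)-7-methylidene-6-(prop-2-en-1-yl)-5-(prop-1-en-2-yl)cycloheptyl acetate | C=C1[C@H](OC(C)=O)C[C@@H]([C@H](C)[C@H](CC=C)OC(C)=O)[C@@H](O[Si](C)(C)C(C)(C)C)[C@H](C(C)=C)[C@H]1CC=C | intermediate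
22 | (3aS,4R,5S,7R,8aR)-5-[(2S,3S)-3-acetoxyhex-5-en-2-yl]-4-(tert-butyldimethylsilyloxy)-3-methyl-8-methylidene-1,3a,4,5,6,7,8,8a-octahydroazulen-7-yl acetate (not isolated) | C=C1[C@H](OC(C)=O)C[C@@H]([C@H](C)[C@H](CC=C)OC(C)=O)[C@@H](O[Si](C)(C)C(C)(C)C)[C@@H]2C(C)=CC[C@@H]12 | intermediate
23 | (3aS,4R,5S,7R,8aR)-5-[(2S,3S)-3-acetoxy-6-methylhept-5-en-2-yl]-4-(tert-butyldimethylsilyloxy)-3-methyl-8-methylidene-1,3a,4,5,6,7,8,8a-octahydroazulen-7-yl acetate | C=C1[C@H](OC(C)=O)C[C@@H]([C@H](C)[C@H](CC=C(C)C)OC(C)=O)[C@@H](O[Si](C)(C)C(C)(C)C)[C@@H]2C(C)=CC[C@@H]12 | intermediate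
24 | (3aS,4R,5S,7R,8aR)-5-[(2S,3S)-3-acetoxy-6-methylhept-5-en-2-yl]-4-hydroxy-3-methyl-8-methylidene-1,3a,4,5,6,7,8,8a-octahydroazulen-7-yl acetate (CNP0151479.2) | C=C1[C@H](OC(C)=O)C[C@@H]([C@H](C)[C@H](CC=C(C)C)OC(C)=O)[C@@H](O)[C@@H]2C(C)=CC[C@@H]12 | target

Total step count: 17. Longest linear sequence: 17 steps, from cycloheptene.

Steps most likely to fail

Step 16. The ring closure may stall at the hindered isopropenyl group while the side-chain allyl group oligomerises by cross-metathesis, or the trisubstituted olefin may cap the C1 allyl group before it cyclises. The fallback moves the ring closure to the ketone stage, where only the two reacting olefins are present. It sets out from 15: Grubbs II in CH2Cl2 at 40 °C should give the trans-fused bicyclic ketone (2S)-2-[(3aS,4R,5S,8aR)-4-(tert-butyldimethylsilyloxy)-3-methyl-8-oxo-1,3a,4,5,6,7,8,8a-octahydroazulen-5-yl]-N-methoxy-N-methylpropanamide F1. Enolate hydroxylation (KHMDS, sulfonyloxaziridine) then gives the 7-hydroxy ketone F2, Lombardo methylenation the 8-methylidene alcohol F3, DIBAL-H the aldehyde F4, and allylboration with (−)-Ipc2B(allyl) the homoallylic diol F5. Acetylation of the diol comes back to the route at 22, now isolated, which is converted to 23 by cross-metathesis with 2-methyl-2-butene alone.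

Step 9. Oxidation may start at the silyloxy-bearing allylic C–H, proceed with allylic transposition, or over-oxidise. The fallback oxidises while the C6 oxygen is still an acyloxy group that deactivates its C–H. It sets out from 10: CrO3·3,5-dimethylpyrazole should give the enone lactone (3S,3aS,8aS)-3-methyl-3,3a,4,5-tetrahydro-2H-cyclohepta[b]furan-2,6(8aH)-dione F6. Weinreb aminolysis (MeNH(OMe)·HCl, AlMe3) then gives the hydroxy enone (2S)-2-[(1S,2S)-2-hydroxy-5-oxocyclohept-3-en-1-yl]-N-methoxy-N-methylpropanamide F7, and silylation with TBSOTf comes back to the route at 13.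

Step 11. Facial discrimination in the attack of the oxaziridine on enolate 16 may be poor, or the α-hydroxy ketone may epimerise. The fallback corrects C9 by SN2 inversion instead of relying on kinetic facial control. It sets out from 15: the undesired C9 epimer of the hydroxy ketone, (6S)-configured F8, is separated and methylenated (Lombardo) to the epimeric allylic alcohol F9. This is esterified with inversion under Mitsunobu conditions (4-nitrobenzoic acid, PPh3, DIAD) to the (6R)-4-nitrobenzoate F10, and methanolysis (K2CO3, MeOH) comes back to the route at 18.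

Further compounds
F1 | step 16 | (2S)-2-[(3aS,4R,5S,8aR)-4-(tert-butyldimethylsilyloxy)-3-methyl-8-oxo-1,3a,4,5,6,7,8,8a-octahydroazulen-5-yl]-N-methoxy-N-methylpropanamide | O=C1CC[C@@H]([C@H](C)C(=O)N(C)OC)[C@@H](O[Si](C)(C)C(C)(C)C)[C@@H]2C(C)=CC[C@@H]12
F2 | step 16 | (2S)-2-[(3aS,4R,5S,7R,8aR)-4-(tert-butyldimethylsilyloxy)-7-hydroxy-3-methyl-8-oxo-1,3a,4,5,6,7,8,8a-octahydroazulen-5-yl]-N-methoxy-N-methylpropanamide | O=C1[C@H](O)C[C@@H]([C@H](C)C(=O)N(C)OC)[C@@H](O[Si](C)(C)C(C)(C)C)[C@@H]2C(C)=CC[C@@H]12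
F3 | step 16 | (2S)-2-[(3aS,4R,5S,7R,8aR)-4-(tert-butyldimethylsilyloxy)-7-hydroxy-3-methyl-8-methylidene-1,3a,4,5,6,7,8,8a-octahydroazulen-5-yl]-N-methoxy-N-methylpropanamide | C=C1[C@H](O)C[C@@H]([C@H](C)C(=O)N(C)OC)[C@@H](O[Si](C)(C)C(C)(C)C)[C@@H]2C(C)=CC[C@@H]12
F4 | step 16 | (2S)-2-[(3aS,4R,5S,7R,8aR)-4-(tert-butyldimethylsilyloxy)-7-hydroxy-3-methyl-8-methylidene-1,3a,4,5,6,7,8,8a-octahydroazulen-5-yl]propanal | C=C1[C@H](O)C[C@@H]([C@H](C)C=O)[C@@H](O[Si](C)(C)C(C)(C)C)[C@@H]2C(C)=CC[C@@H]12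
F5 | step 16 | (3aS,4R,5S,7R,8aR)-4-(tert-butyldimethylsilyloxy)-5-[(2S,3S)-3-hydroxyhex-5-en-2-yl]-3-methyl-8-methylidene-1,3a,4,5,6,7,8,8a-octahydroazulen-7-ol | C=C1[C@H](O)C[C@@H]([C@H](C)[C@H](CC=C)O)[C@@H](O[Si](C)(C)C(C)(C)C)[C@@H]2C(C)=CC[C@@H]12
F6 | step 9 | (3S,3aS,8aS)-3-methyl-3,3a,4,5-tetrahydro-2H-cyclohepta[b]furan-2,6(8aH)-dione | O=C1CC[C@H]2[C@H](C)C(=O)O[C@H]2C=C1
F7 | step 9 | (2S)-2-[(1S,2S)-2-hydroxy-5-oxocyclohept-3-en-1-yl]-N-methoxy-N-methylpropanamide | O=C1CC[C@@H]([C@H](C)C(=O)N(C)OC)[C@@H](O)C=C1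
F8 | step 11 | (2S)-2-[(1S,2R,3S,4R,6S)-2-(tert-butyldimethylsilyloxy)-6-hydroxy-5-oxo-4-(prop-2-en-1-yl)-3-(prop-1-en-2-yl)cycloheptyl]-N-methoxy-N-methylpropanamide | O=C1[C@@H](O)C[C@@H]([C@H](C)C(=O)N(C)OC)[C@@H](O[Si](C)(C)C(C)(C)C)[C@H](C(C)=C)[C@H]1CC=C
F9 | step 11 | (2S)-2-[(1S,2R,3S,4R,6S)-2-(tert-butyldimethylsilyloxy)-6-hydroxy-5-methylidene-4-(prop-2-en-1-yl)-3-(prop-1-en-2-yl)cycloheptyl]-N-methoxy-N-methylpropanamide | C=C1[C@@H](O)C[C@@H]([C@H](C)C(=O)N(C)OC)[C@@H](O[Si](C)(C)C(C)(C)C)[C@H](C(C)=C)[C@H]1CC=C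
F10 | step 11 | (1R,3S,4R,5S,6R)-4-(tert-butyldimethylsilyloxy)-3-[(2S)-1-(methoxy(methyl)amino)-1-oxopropan-2-yl]-7-methylidene-6-(prop-2-en-1-yl)-5-(prop-1-en-2-yl)cycloheptyl 4-nitrobenzoate | C=C1[C@H](OC(=O)c2ccc(cc2)[N+](=O)[O-])C[C@@H]([C@H](C)C(=O)N(C)OC)[C@@H](O[Si](C)(C)C(C)(C)C)[C@H](C(C)=C)[C@H]1CC=C
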